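1. Cuts, last-made first: the butyrate and acetate C–O bonds and the two C–Cl bonds, leading back to an indane with CO2Me on C4, CH2CO2Me on C5 and CH2OTBS on C6.
2. Then, in one disconnection, C4–C(=O) and C5–CH2 (malonate C–C insertion into a C4–C5 aryne) together with the ring bonds C3a–C7a and C6–C7 (cycloaromatisation of a triyne).
3. Finally the diyne C(sp)–C(sp) bond (Cadiot–Chodkiewicz) and the two alkyne carbons of a 1,6-diyne made from 3,3-dimethylglutaric anhydride.
4. Forward: the open chain is joined first, the cyclopentane and benzene rings then arise together in step 6, and five functional-group steps finish the target.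
5. Enabling feature (indane numbering, C2 = CMe2): C4 carries a one-carbon arm and C5 a two-carbon arm side by side, the homophthalate pattern of an aryne/malonate insertion; C1–C2–C3 is a three-atom gem-dimethyl tether between C3a and C7a; C7 carries only H, as a terminal alkyne carbon would.
6. Stereochemistry: the target has no stereocentre and no stereogenic double bond, so nothing has to be set.

Key step: step 6

Remark on the chemistry: locants follow the indane numbering above throughout (C4 = acetoxymethyl arm, C5 = chloroethyl arm, C6 = butyrate arm), also where a systematic name could use lower locants. TBS = tert-butyldimethylsilyl. Silyl ether 6 is assumed to be bought as such.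

Step 1
Reactants: 1 3,3-dimethylglutaric anhydride
Product: 2 3,3-dimethylpentane-1,5-diol
Conditions: LiAlH4, THF, 0 °C to reflux; aq. NaOH work-up
Reagents that add atoms: none
Why: Hydride reduction of a cyclic anhydride with LiAlH4 takes both acyl carbons to the primary alcohol level, and the quaternary carbon carries nothing that could interfere.

Step 2
Reactants: 2 3,3-dimethylpentane-1,5-diol
Product: 3 3,3-dimethylpentanedial
Conditions: (COCl)2, DMSO, CH2Cl2, −78 °C; Et3N, −78 °C to rt; used crude
Reagents that add atoms: none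
Why: Swern oxidation activates both hydroxyl groups at low temperature before any aldehyde is released, which avoids the lactol-to-lactone over-oxidation that 1,5-diols suffer with other oxidants.

Step 3
Reactants: 3 3,3-dimethylpentanedial; 4 dimethyl (1-diazo-2-oxopropyl)phosphonate
Product: 5 4,4-dimethylhepta-1,6-diyne
Conditions: 4 (2.5 equiv), K2CO3, MeOH, 0 °C to rt; pentane extraction, careful distillation
Reagents that add atoms: none
Why: Twofold Ohira–Bestmann (Seyferth–Gilbert) homologation, in which the diazomethylphosphonate anion released from 4 by methanolysis olefinates each aldehyde and loss of N2 with 1,2-hydrogen shift gives the terminal alkyne under conditions mild enough for enolisable aldehydes.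

Step 4
Reactants: 6 tert-butyldimethyl(prop-2-yn-1-yloxy)silane
Product: 7 [(3-bromoprop-2-yn-1-yl)oxy](tert-butyl)dimethylsilane
Conditions: NBS, AgNO3 (cat.), acetone, rt
Reagents that add atoms: N-bromosuccinimide, O=C1CCC(=O)N1Br
Why: AgNO3-catalysed electrophilic bromination of a terminal alkyne is the standard entry to 1-bromoalkynes and leaves the silyl ether untouched.

Step 5
Reactants: 5 4,4-dimethylhepta-1,6-diyne; 7 [(3-bromoprop-2-yn-1-yl)oxy](tert-butyl)dimethylsilane
Product: 8 tert-butyl[(7,7-dimethyldeca-2,4,9-triyn-1-yl)oxy]dimethylsilane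
Conditions: 5 (3 equiv), CuCl (cat.), NH2OH·HCl, n-BuNH2 (30% aq.), Et2O, 0 °C; 7 added slowly; excess 5 recovered by distillation
Reagents that add atoms: none
Why: Cadiot–Chodkiewicz coupling joins one terminal alkyne of 5 to the bromoalkyne as an unsymmetrical 1,3-diyne, the excess of symmetric 5 and slow addition of 7 holding back double coupling while hydroxylamine keeps the copper monovalent and so suppresses oxidative homocoupling.

Step 6
Reactants: 8 tert-butyl[(7,7-dimethyldeca-2,4,9-triyn-1-yl)oxy]dimethylsilane; 9 dimethyl malonate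
Product: 12 methyl 6-({[tert-butyl(dimethyl)silyl]oxy}methyl)-5-(2-methoxy-2-oxoethyl)-2,2-dimethyl-2,3-dihydro-1H-indene-4-carboxylate, via aryne 10 (not isolated), via cyclobutenoxide 11 (not isolated)
Conditions: 9 (5 equiv), Cs2CO3 (0.3 equiv, dried, finely powdered), 1,2-dichlorobenzene (0.01 M in 8), 180 °C, sealed tube; cooled and filtered through silica
Reagents that add atoms: none
Why: Proposed new method: heating should drive an intramolecular hexadehydro-Diels–Alder reaction in which the 1,3-diyne (future C3a, C4, C5, C6) and the tethered terminal alkyne (future C7a, C7) combine, probably stepwise through a diradical, to aryne 10, while Cs2CO3 turns part of 9 into its cesium enolate and CsHCO3; the enolate carbon then adds to C5, the C4 carbanion closes on an ester carbonyl to the cesium cyclobutenoxide 11, and retro-aldol-type opening of 11 leaves CH2CO2Me on C5 and CO2Me on C4 as the cesium arylacetate enolate, which excess 9 protonates to 12 while the cesium enolate of 9 is re-formed. The closest known reaction types are the thermal cycloaromatisation of tethered triynes with in situ trapping of the aryne and the acyl-alkylation (C–C insertion) of fluoride-generated arynes with malonates, which have not been run together on a thermally generated aryne. The cyclopentane ring closes by the C3a–C7a bond across the CH2–CMe2–CH2 tether, the gem-dimethyl group favouring the folded conformer (Thorpe–Ingold effect), and the benzene ring closes by the C6–C7 bond of the same formal (4+2) event, whereas the four-membered ring of 11 (4-exo-trig attack on the ester) is opened again. No stereocentre is created. The selectivity needed is attack of the enolate carbon at C5 and not C4, which the fused five-membered ring should secure by widening the internal angle at C5 and placing the developing carbanion at C4 next to the strained ring fusion. Chemoselectivity toward the base-sensitive triyne is served by the substoichiometric Cs2CO3, the high dilution and the excess of 9, which also outcompetes trapping of 10 by the terminal alkyne of unreacted 8.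

Step 7
Reactants: 12 methyl 6-({[tert-butyl(dimethyl)silyl]oxy}methyl)-5-(2-methoxy-2-oxoethyl)-2,2-dimethyl-2,3-dihydro-1H-indene-4-carboxylate
Product: 13 2-[6-({[tert-butyl(dimethyl)silyl]oxy}methyl)-4-(hydroxymethyl)-2,2-dimethyl-2,3-dihydro-1H-inden-5-yl]ethan-1-ol
Conditions: LiAlH4, THF, 0 °C to rt; aq. potassium sodium tartrate work-up
Reagents that add atoms: none
Why: LiAlH4 hydride reduction takes both the hindered benzoate and the arylacetate ester to primary alcohols, the silyl ether is inert, and the non-acidic work-up avoids acid-promoted cyclisation of the diol to an isochroman.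

Step 8
Reactants: 13 2-[6-({[tert-butyl(dimethyl)silyl]oxy}methyl)-4-(hydroxymethyl)-2,2-dimethyl-2,3-dihydro-1H-inden-5-yl]ethan-1-ol
Product: 15 tert-butyl{[5-(2-chloroethyl)-4-(chloromethyl)-2,2-dimethyl-2,3-dihydro-1H-inden-6-yl]methoxy}dimethylsilane, via bis-mesylate 14 (not isolated)
Conditions: MsCl (3 equiv), Et3N, CH2Cl2, −20 to 0 °C; then LiCl, DMF, 50 °C
Reagents that add atoms: lithium chloride, [Li+].[Cl-]; methanesulfonyl chloride, CS(=O)(=O)Cl (supplies the mesyl groups of 14, which are lost again)
Why: Mesylation with excess MsCl/Et3N activates both primary alcohols faster than a mono-activated diol can cyclise, and SN2 displacement by chloride in DMF (Finkelstein-type exchange) then converts both mesylates into chlorides without touching the silyl ether.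

Step 9
Reactants: 15 tert-butyl{[5-(2-chloroethyl)-4-(chloromethyl)-2,2-dimethyl-2,3-dihydro-1H-inden-6-yl]methoxy}dimethylsilane
Product: 16 [6-({[tert-butyl(dimethyl)silyl]oxy}methyl)-5-(2-chloroethyl)-2,2-dimethyl-2,3-dihydro-1H-inden-4-yl]methyl acetate
Conditions: CsOAc (1.1 equiv), DMF, rt
Reagents that add atoms: cesium acetate, CC(=O)[O-].[Cs+]
Why: SN2 displacement by acetate is much faster at a benzylic chloride than at an unactivated primary alkyl chloride, so one equivalent at room temperature should exchange only the C4 chloromethyl group, and acetate is too weak a base to eliminate HCl from the chloroethyl arm.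

Step 10
Reactants: 16 [6-({[tert-butyl(dimethyl)silyl]oxy}methyl)-5-(2-chloroethyl)-2,2-dimethyl-2,3-dihydro-1H-inden-4-yl]methyl acetate
Product: 17 [5-(2-chloroethyl)-6-(hydroxymethyl)-2,2-dimethyl-2,3-dihydro-1H-inden-4-yl]methyl acetate
Conditions: HF·pyridine, pyridine, THF, 0 °C to rt
Reagents that add atoms: none
Why: Fluoride-mediated desilylation under buffered acidic conditions frees the benzylic alcohol without ever forming an alkoxide, which under basic fluoride conditions could displace the neighbouring chloroethyl chloride (isochroman formation) or cleave the acetate.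

Step 11
Reactants: 17 [5-(2-chloroethyl)-6-(hydroxymethyl)-2,2-dimethyl-2,3-dihydro-1H-inden-4-yl]methyl acetate
Product: 18 [4-(acetoxymethyl)-5-(2-chloroethyl)-2,2-dimethyl-2,3-dihydro-1H-inden-6-yl]methyl butanoate (CNP0321917.0)
Conditions: butanoyl chloride, pyridine, DMAP (cat.), CH2Cl2, 0 °C to rt
Reagents that add atoms: butanoyl chloride, CCCC(Cl)=O
Why: DMAP-catalysed acylation (nucleophilic catalysis) of the primary benzylic alcohol installs the butyrate under conditions to which the acetate and the alkyl chloride are inert.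

**Compound list**
1 | 3,3-dimethylglutaric anhydride (4,4-dimethyloxane-2,6-dione) | CC1(C)CC(=O)OC(=O)C1 | starting material
2 | 3,3-dimethylpentane-1,5-diol | OCCC(C)(C)CCO | intermediate
3 | 3,3-dimethylpentanedial | O=CCC(C)(C)CC=O | intermediate
4 | dimethyl (1-diazo-2-oxopropyl)phosphonate | CC(=O)C(=[N+]=[N-])P(=O)(OC)OC | starting material
5 | 4,4-dimethylhepta-1,6-diyne | C#CCC(C)(C)CC#C | intermediate
6 | tert-butyldimethyl(prop-2-yn-1-yloxy)silane | C#CCO[Si](C)(C)C(C)(C)C | starting material
7 | [(3-bromoprop-2-yn-1-yl)oxy](tert-butyl)dimethylsilane | BrC#CCO[Si](C)(C)C(C)(C)C | intermediate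
8 | tert-butyl[(7,7-dimethyldeca-2,4,9-triyn-1-yl)oxy]dimethylsilane | C#CCC(C)(C)CC#CC#CCO[Si](C)(C)C(C)(C)C | intermediate
9 | dimethyl malonate | COC(=O)CC(=O)OC | starting material
10 | 6-({[tert-butyl(dimethyl)silyl]oxy}methyl)-2,2-dimethyl-4,5-didehydro-2,3-dihydro-1H-indene (C4–C5 aryne, not isolated) | CC1(C)CC2=C(C1)C#CC(CO[Si](C)(C)C(C)(C)C)=C2 | intermediate
11 | cesium alkoxide of the cyclobutene-fused adduct, four-membered ring C4–C(O−)(OMe)–CH(CO2Me)–C5 (not isolated; either relative configuration, both stereocentres vanish on ring opening) | COC(=O)C1c2c(CO[Si](C)(C)C(C)(C)C)cc3c(c2C1([O-])OC)CC(C)(C)C3.[Cs+] | intermediate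
12 | methyl 6-({[tert-butyl(dimethyl)silyl]oxy}methyl)-5-(2-methoxy-2-oxoethyl)-2,2-dimethyl-2,3-dihydro-1H-indene-4-carboxylate | COC(=O)Cc1c(CO[Si](C)(C)C(C)(C)C)cc2c(c1C(=O)OC)CC(C)(C)C2 | intermediate
13 | 2-[6-({[tert-butyl(dimethyl)silyl]oxy}methyl)-4-(hydroxymethyl)-2,2-dimethyl-2,3-dihydro-1H-inden-5-yl]ethan-1-ol | OCc1c(CCO)c(CO[Si](C)(C)C(C)(C)C)cc2c1CC(C)(C)C2 | intermediate
14 | 2-[6-({[tert-butyl(dimethyl)silyl]oxy}methyl)-4-{[(methanesulfonyl)oxy]methyl}-2,2-dimethyl-2,3-dihydro-1H-inden-5-yl]ethyl methanesulfonate (not isolated) | CS(=O)(=O)OCc1c(CCOS(C)(=O)=O)c(CO[Si](C)(C)C(C)(C)C)cc2c1CC(C)(C)C2 | intermediate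
15 | tert-butyl{[5-(2-chloroethyl)-4-(chloromethyl)-2,2-dimethyl-2,3-dihydro-1H-inden-6-yl]methoxy}dimethylsilane | ClCc1c(CCCl)c(CO[Si](C)(C)C(C)(C)C)cc2c1CC(C)(C)C2 | intermediate
16 | [6-({[tert-butyl(dimethyl)silyl]oxy}methyl)-5-(2-chloroethyl)-2,2-dimethyl-2,3-dihydro-1H-inden-4-yl]methyl acetate | CC(=O)OCc1c(CCCl)c(CO[Si](C)(C)C(C)(C)C)cc2c1CC(C)(C)C2 | intermediate
17 | [5-(2-chloroethyl)-6-(hydroxymethyl)-2,2-dimethyl-2,3-dihydro-1H-inden-4-yl]methyl acetate | CC(=O)OCc1c(CCCl)c(CO)cc2c1CC(C)(C)C2 | intermediate
18 | [4-(acetoxymethyl)-5-(2-chloroethyl)-2,2-dimethyl-2,3-dihydro-1H-inden-6-yl]methyl butanoate | CCCC(=O)OCc1cc2c(c(COC(C)=O)c1CCCl)CC(C)(C)C2 | target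

**Step count**
Total: 11 steps. Longest linear sequence: 10 steps (steps 1, 2, 3, 5, 6, 7, 8, 9, 10, 11); step 4 is a one-step side branch.

**Steps most likely to fail**

1. Step 6 (the step that bears the label). What may go wrong: base-induced prototropic isomerisation or oligomerisation of the triyne before it cyclises, protonation of the C4 carbanion before it closes on the ester (arylation without insertion), or attack of the enolate at C4 instead of C5. The fallback uses known chemistry only, sets out from 8 and returns at 13. Triyne 8 would be heated without base in 1,2-dichlorobenzene in the presence of acetic acid, the established carboxylic-acid trapping of thermally generated arynes. This should place the acetoxy group on C5 and hydrogen on C4 and give 5-acetoxy-6-(TBSOCH2)-2,2-dimethylindane F1. Methanolysis (K2CO3, MeOH) would give the phenol 6-(TBSOCH2)-2,2-dimethylindan-5-ol F2. Magnesium-mediated ortho-formylation (MgCl2, Et3N, paraformaldehyde, MeCN, reflux) can only reach C4, the one free ortho position, and would give 6-(TBSOCH2)-5-hydroxy-2,2-dimethylindane-4-carbaldehyde F3. Triflation (Tf2O, pyridine) would give 6-(TBSOCH2)-4-formyl-2,2-dimethylindan-5-yl trifluoromethanesulfonate F4. Stille coupling with tributyl(vinyl)stannane (Pd(PPh3)4, LiCl, dioxane) would give 6-(TBSOCH2)-5-ethenyl-2,2-dimethylindane-4-carbaldehyde F5. NaBH4 reduction would give [6-(TBSOCH2)-5-ethenyl-2,2-dimethylindan-4-yl]methanol F6, and anti-Markovnikov hydroboration–oxidation (9-BBN, then NaOH/H2O2) would deliver diol 13. Here the C5–C bond comes from cross-coupling and the C4–C bond from electrophilic substitution, so nothing depends on the insertion.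

2. Step 5. What may go wrong: coupling at both ends of the symmetric diyne, oxidative homocoupling of the bromoalkyne, and evaporative loss of the volatile diyne 5. The fallback sets out from 1 and returns at 8, and tells the two chain ends apart from the first step. NaBH4 in THF would reduce anhydride 1 to the lactone 4,4-dimethyloxan-2-one F7. i-Bu2AlH at −78 °C would give the racemic lactol 4,4-dimethyloxan-2-ol F8. Ohira–Bestmann reaction of the lactol with 4 (K2CO3, MeOH) would give 3,3-dimethylhex-5-yn-1-ol F9. Cadiot–Chodkiewicz coupling of F9 with 7, now with a single terminal alkyne and no statistical problem, would give 9-(TBSO)-3,3-dimethylnona-5,7-diyn-1-ol F10. Dess–Martin oxidation would give 9-(TBSO)-3,3-dimethylnona-5,7-diynal F11, and a second Ohira–Bestmann homologation with 4 would give triyne 8.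

3. Step 8. What may go wrong: ring closure of the mono-activated diol to an isochroman before the second hydroxyl is activated and, in step 9, incomplete discrimination between the two chlorides. The fallback sets out from 12 and returns at 16, and tells the two arms apart at the ester stage. LiOH in aqueous THF should hydrolyse only the unhindered aliphatic ester, the benzoate being flanked by two ortho substituents, to give [6-(TBSOCH2)-4-(methoxycarbonyl)-2,2-dimethylindan-5-yl]acetic acid F12. BH3·SMe2 would reduce the acid selectively to methyl 6-(TBSOCH2)-5-(2-hydroxyethyl)-2,2-dimethylindane-4-carboxylate F13. Appel chlorination (PPh3, CCl4) would give methyl 6-(TBSOCH2)-5-(2-chloroethyl)-2,2-dimethylindane-4-carboxylate F14. i-Bu2AlH would reduce the benzoate to [6-(TBSOCH2)-5-(2-chloroethyl)-2,2-dimethylindan-4-yl]methanol F15, and acetylation (Ac2O, pyridine, DMAP) would give 16.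

**Further compounds**
F1 | step 6 | 5-acetoxy-6-(TBSOCH2)-2,2-dimethylindane | CC(=O)Oc1cc2c(cc1CO[Si](C)(C)C(C)(C)C)CC(C)(C)C2
F2 | step 6 | 6-(TBSOCH2)-2,2-dimethylindan-5-ol | Oc1cc2c(cc1CO[Si](C)(C)C(C)(C)C)CC(C)(C)C2
F3 | step 6 | 6-(TBSOCH2)-5-hydroxy-2,2-dimethylindane-4-carbaldehyde | O=Cc1c(O)c(CO[Si](C)(C)C(C)(C)C)cc2c1CC(C)(C)C2
F4 | step 6 | 6-(TBSOCH2)-4-formyl-2,2-dimethylindan-5-yl trifluoromethanesulfonate | O=Cc1c(OS(=O)(=O)C(F)(F)F)c(CO[Si](C)(C)C(C)(C)C)cc2c1CC(C)(C)C2
F5 | step 6 | 6-(TBSOCH2)-5-ethenyl-2,2-dimethylindane-4-carbaldehyde | O=Cc1c(C=C)c(CO[Si](C)(C)C(C)(C)C)cc2c1CC(C)(C)C2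
F6 | step 6 | [6-(TBSOCH2)-5-ethenyl-2,2-dimethylindan-4-yl]methanol | OCc1c(C=C)c(CO[Si](C)(C)C(C)(C)C)cc2c1CC(C)(C)C2
F7 | step 5 | 4,4-dimethyloxan-2-one | CC1(C)CCOC(=O)C1
F8 | step 5 | 4,4-dimethyloxan-2-ol (racemic lactol) | CC1(C)CCOC(O)C1
F9 | step 5 | 3,3-dimethylhex-5-yn-1-ol | C#CCC(C)(C)CCO
F10 | step 5 | 9-(TBSO)-3,3-dimethylnona-5,7-diyn-1-ol | OCCC(C)(C)CC#CC#CCO[Si](C)(C)C(C)(C)C
F11 | step 5 | 9-(TBSO)-3,3-dimethylnona-5,7-diynal | O=CCC(C)(C)CC#CC#CCO[Si](C)(C)C(C)(C)C
F12 | step 8 | [6-(TBSOCH2)-4-(methoxycarbonyl)-2,2-dimethylindan-5-yl]acetic acid | OC(=O)Cc1c(CO[Si](C)(C)C(C)(C)C)cc2c(c1C(=O)OC)CC(C)(C)C2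
F13 | step 8 | methyl 6-(TBSOCH2)-5-(2-hydroxyethyl)-2,2-dimethylindane-4-carboxylate | OCCc1c(CO[Si](C)(C)C(C)(C)C)cc2c(c1C(=O)OC)CC(C)(C)C2
F14 | step 8 | methyl 6-(TBSOCH2)-5-(2-chloroethyl)-2,2-dimethylindane-4-carboxylate | ClCCc1c(CO[Si](C)(C)C(C)(C)C)cc2c(c1C(=O)OC)CC(C)(C)C2
F15 | step 8 | [6-(TBSOCH2)-5-(2-chloroethyl)-2,2-dimethylindan-4-yl]methanol | ClCCc1c(CO[Si](C)(C)C(C)(C)C)cc2c(c1CO)CC(C)(C)C2
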